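## Structural features

The target is one oxolane ring (O1, C2–C5) with three substituted ring carbons. C2 carries an n-pentyl chain (first carbon C1″), C3 a tetradecanoyloxy group, and C5 an exocyclic secondary carbinol C1′ that continues into a non-8-enyl chain ending in a terminal alkene. The configuration is 2S,3S,5R,1′R.

The stereocentres form two adjacent pairs, C2/C3 (pentyl and acyloxy cis) and C5/C1′ (threo), separated by the C4 methylene. The C5 side chain is trans to the substituents on C2 and C3.

Fragile points are the terminal alkene (no hydrogenation, hydrogenolysis or late electrophilic oxidants) and the secondary ester, which is base-labile and, if present early, a participating neighbour for any cation at C2. The α-oxygenated aldehyde and lactol intermediates epimerise or ionise easily.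

The difficulty is twofold. The two secondary oxygens at C3 and C1′ must be told apart so that only C3 is acylated. The pentyl group must also be placed on C2 cis to the C3 oxygen, the more crowded arrangement.

The key step uses the segment O–C3–C4–C5–O1. Its two oxygens lie on the same side of the C3–C4–C5 chain, as in cis-cyclopent-2-ene-1,4-diol, and the two alkene carbons of that ring correspond to C2 and C1′. Cleaving the alkene of the enantiopure mono-silylated diol delivers C3 and C5 correctly configured. The one free hydroxyl (the future O1) closes onto the C2 aldehyde, so C2 (lactol) and C1′ (aldehyde) are chemically distinct from the outset.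

The C3 oxygen is kept as a non-participating silyl ether until after the C2 substitution. An acyl group there, the final tetradecanoate included, would steer the pentyl group to the trans face.

## Logic of the disconnections

**19 to 18.** Only the O–Si bond at C1′ is cut. Keeping this hydroxyl masked to the end is what allows C3 alone to be acylated, so the precursor has no free hydroxyl beside the ester. The forward step must remove a hindered silyl ether without base, so that the ester is neither cleaved nor moved.

**18 to 16 and 17.** The acyl C–O bond at C3 is cut. The ester is the most labile group and would participate at C2, so it is attached only after all C–C bonds exist. The cut removes fourteen carbons and leaves the simple acid 17. It demands that the C3 hydroxyl of 16 be the only free one and that acylation copes with a hydroxyl cis to the pentyl group.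

**16 to 15.** The O–Si bond at C3 is cut. The gain is that both secondary oxygens are then silyl ethers of different size, which can be introduced at different stages. The forward step must cleave the smaller silyl ether and leave the larger one at C1′.

**15 to 10 and 11 (through 12, 13 and 14).** The C2–C1″ bond is cut. C2 is bonded to O1 and is therefore an acetal-level carbon in disguise: it becomes cation 14, and the pentyl group becomes nucleophile 13, made from 11 by way of 12. This removes the pentyl chain and the C2 stereocentre and leaves 10 with C2 as a mixed acetal. The forward step must bring the nucleophile in cis to the C3 oxygen and trans to the C5 side chain. That requires an ether, not an ester, at C3 and an ionisation that spares the other silyl ethers.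

**10 to 9.** The O–Si bond at C1′ is cut. The only free hydroxyl of 9 is capped with the more robust silyl group. The forward step must not disturb the acid-sensitive acetal at C2.

**9 to 6 and 7 (through 8).** The C1′–C2′ bond is cut. A carbinol next to a ring oxygen is the retron for addition of an organomagnesium reagent to an α-alkoxy aldehyde. This removes nine carbons and the C1′ stereocentre. The forward step needs chelation between the carbonyl oxygen and O1 to obtain 1′R, and C2 must be masked against the reagent.

**6 to 5.** The anomeric O–Si bond is cut. This exposes the lactol that the key step produces. The forward step must silylate the hemiacetal hydroxyl without epimerising the neighbouring aldehyde-bearing C5.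

**5 to 3 (through 4).** The O1–C2 bond of the lactol is cut and C2 and C1′ are rejoined as an alkene. A heterocycle with two different carbonyl termini and two stereocentres becomes a five-membered carbocycle whose cis-1,4-dioxygenation is available by enzymatic desymmetrisation. The forward cleavage must leave both carbinol carbons untouched, and exactly one of the two oxygens must be free so that the termini are differentiated.

**3 to 2 to 1.** The O–Si bond on the future C3 oxygen is cut and the acetate on the future O1 is restored. Commercial 1 has its free hydroxyl on the carbon that must carry the silyl ether, so the two oxygen substituents are exchanged in two operations. Neither step may allow acyl or silyl migration across the ring, which would erode the enantiomeric purity.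

## Other disconnections considered

**Alternative 1:** The ring would be cut at C4–C5 and O1–C2, giving aldehyde A1, (R)-2-(benzyloxy)undec-10-enal, and allylsilane A2, (R)-dimethyl(oct-1-en-3-yl)phenylsilane.

- **Forward key step.** SnCl4 would chelate the carbonyl and benzyloxy oxygens of A1. The terminal alkene carbon of A2 would add anti to silicon (C4–C5), silicon would shift to the neighbouring carbon, and the alkoxide would close O1–C2 to give the 2,5-trans silyl oxolane A3.
- **In its favour.** The annulation is convergent. Both side chains are already complete in A1 and A2, and the ring is formed together with C2, C3 and C5, with C1′ relayed by chelation. On convergence and on stereocentres set per step this plan is better than the chosen one.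
- **Against it.**
  - Silicon in A3 is trans to pentyl. Tamao–Fleming oxidation, which retains configuration, would give alcohol A4 with C3 epimeric to the target.
  - A Mitsunobu esterification of A4 with tetradecanoic acid would correct C3 and install the ester in one operation. That is elegant on paper, but it is an SN2 displacement at a crowded ring carbon where elimination competes.
  - Unmasking the phenyldimethylsilyl group needs an electrophile (bromine or Hg(OAc)2 with peracid), which endangers the terminal alkene.
  - The benzyl ether cannot be removed by hydrogenolysis for the same reason.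
  - A1 and A2 each need their own enantioselective preparation.
- **Comparison.** Both plans rely on chelation control for the C5/C1′ pair and are equal there. The chosen plan takes C3 with the correct configuration from the starting material and never exposes the alkene to an electrophile, so it is better on functional-group compatibility. The linear sequence of this alternative would be comparable or shorter, but the total count would be higher.

**Alternative 2:** The cut is at O1–C2 together with the C1″–carbonyl bond of a lactone spanning C2 and the C3 oxygen. The precursor is enediol A5, (1R,3S)-1-[(4R)-2,2-dimethyl-1,3-dioxolan-4-yl]pent-4-ene-1,3-diol.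

- **Forward key step.** Divalent palladium (PdCl2, with CuCl2 as reoxidant, under CO) would activate the alkene. The C5 hydroxyl would add to the internal carbon, CO would insert into the C1″–Pd bond, and the C3 hydroxyl would capture the acylpalladium, giving the cis-fused bicyclic lactone A6.
- **In its favour.** The 2,3-cis relationship is enforced by the ring fusion and not by facial selectivity of an intermolecular attack. On this point the alternative is better than the chosen plan. The C3 and C1′ oxygens are differentiated as lactone and acetonide, which equals the chosen plan.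
- **Against it.**
  - A6 carries only two of the five pentyl carbons. The rest must be added by lactone reduction, Wittig olefination and hydrogenation, and the hydrogenation must precede any introduction of the terminal alkene.
  - The acetonide must afterwards be elaborated into the dec-9-enyl carbinol by a second C–C coupling.
  - A5 needs a multistep chiral-pool preparation.
  - The key step requires carbon monoxide and stoichiometric CuCl2.
- **Comparison.** The alternative is stronger in ring-forming stereocontrol and weaker in step economy. The chosen plan attaches each side chain in one step, and the post-key sequence here would be clearly longer.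

**Alternative 3:** The cut is at O1–C2 and C2–C1″, leading back to diazoketone A7, (4R)-1-diazo-4-[(4R)-2,2-dimethyl-1,3-dioxolan-4-yl]-4-(prop-2-en-1-yloxy)butan-2-one.

- **Forward key step.** Cu(acac)2 would generate a copper carbenoid. The allyl ether oxygen would capture it to give a cyclic oxonium ylide, and a [2,3]-shift would move the allyl group from O1 to C2, giving the 2,5-trans oxolan-3-one A8.
- **In its favour.** The 2,5-trans relationship is set by a concerted rearrangement in the ring-forming step itself. On this point the alternative is better than the chosen plan, where 2,5-trans follows only indirectly from the facial selectivity at C2. The catalyst loading is low and one step forms the ring and a C–C bond.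
- **Against it.**
  - C3 arrives as a ketone and must be reduced from the face opposite the C2 substituent. The chosen plan draws C3 from the starting material and is better there.
  - The allyl group must be lengthened by two carbons and saturated before the terminal alkene exists.
  - The diazoketone requires diazomethane chemistry.
  - The acetonide again has to be turned into the long carbinol chain.
- **Comparison.** Both plans build C2 next to a C3 oxygen function and must control the cis relationship by a reagent approach, so they are equal in kind. The alternative would need noticeably more steps overall.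

Key step: step 3

Remark on the chemistry: compounds 5, 6, 9 and 10 are taken as mixtures of C2 anomers, which is harmless because C2 becomes planar in 14. Ring positions are named by the target numbering (O1, C2 pentyl, C3, C4, C5, carbinol C1′, first pentyl carbon C1″).

## Route

Step 1
Reactants: 1 (1S,4R)-cis-4-acetoxycyclopent-2-en-1-ol
Product: 2 (1R,4S)-4-(tert-butyldimethylsilyloxy)cyclopent-2-en-1-yl acetate
Conditions: TBSCl, imidazole, DMF, 0 °C → rt
Reagents that add atoms: tert-butyldimethylsilyl chloride, CC(C)(C)[Si](C)(C)Cl
Why: Standard imidazole-mediated silylation of a secondary alcohol; no stereocentre is touched and the acetate does not migrate under these near-neutral conditions.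

Step 2
Reactants: 2 (1R,4S)-4-(tert-butyldimethylsilyloxy)cyclopent-2-en-1-yl acetate
Product: 3 (1R,4S)-4-(tert-butyldimethylsilyloxy)cyclopent-2-en-1-ol
Conditions: K2CO3 (0.2 equiv), MeOH, 0 °C → rt
Reagents that add atoms: none
Why: Base-catalysed transesterification (methanolysis of an acetate) frees the hydroxyl on the carbon that becomes C5 while the silyl ether on the future C3 oxygen stays; the two oxygens have thereby exchanged roles relative to 1, which places the free hydroxyl on the R carbon as required.

Step 3
Reactants: 3 (1R,4S)-4-(tert-butyldimethylsilyloxy)cyclopent-2-en-1-ol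
Product: 5 (2R,4S)-4-(tert-butyldimethylsilyloxy)-5-hydroxyoxolane-2-carbaldehyde (both anomers), via hydroxy dialdehyde 4 (not isolated)
Conditions: O3, NaHCO3 (solid), CH2Cl2, −78 °C; then Me2S, −78 °C → rt; crude product used directly
Reagents that add atoms: ozone, [O-][O+]=O
Why: Ozone adds to the ring alkene by 1,3-dipolar cycloaddition, the primary ozonide fragments and recombines (Criegee mechanism), and Me2S reduces the peroxidic material to hydroxy dialdehyde 4 without touching the silyl ether. In 4 the free hydroxyl is 1,4-related to the formyl carbon on the silyloxy side, so it adds to that carbonyl in a 5-exo-trig hemiacetalisation and closes the oxolane (O1–C2), whereas addition to the other formyl group would require a three-membered ring. The closest known reaction type is the ozonolysis of hydroxy cycloalkenes and of cis-3,5-dioxygenated cyclopentenes, whose γ-hydroxy aldehydes are obtained as lactols. No bond at either carbinol carbon is broken, so C3 (S) and C5 (R) are carried over unchanged and appear trans on the new ring. The only new stereocentre is the anomeric C2, deliberately left uncontrolled because it is planarised in step 7. The selectivity the step needs is the differentiation of the two formyl groups, and it is secured by the fact that only one oxygen of 3 is free. The cold, buffered, non-aqueous reductive work-up is chosen to keep the C5 α-oxy aldehyde from epimerising and the silyl group from moving to the free oxygen of 4, which would interchange the two termini.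

Step 4
Reactants: 5 (2R,4S)-4-(tert-butyldimethylsilyloxy)-5-hydroxyoxolane-2-carbaldehyde (both anomers)
Product: 6 (2R,4S)-4,5-bis(tert-butyldimethylsilyloxy)oxolane-2-carbaldehyde (both anomers)
Conditions: TBSCl, imidazole, CH2Cl2, −20 → 0 °C
Reagents that add atoms: tert-butyldimethylsilyl chloride, CC(C)(C)[Si](C)(C)Cl
Why: Imidazole-mediated silylation of the hemiacetal hydroxyl locks C2 as a mixed silyl acetal that is inert to Grignard reagents yet ionisable later; the aldehyde offers no hydroxyl, and using the same silyl group as on C3 makes any 1,2-silyl shift between the neighbouring oxygens degenerate.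

Step 5
Reactants: 6 (2R,4S)-4,5-bis(tert-butyldimethylsilyloxy)oxolane-2-carbaldehyde (both anomers); 7 9-bromonon-1-ene
Product: 9 (1R)-1-[(2R,4S)-4,5-bis(tert-butyldimethylsilyloxy)oxolan-2-yl]dec-9-en-1-ol (both anomers), via non-8-enylmagnesium bromide 8 (not isolated)
Conditions: 7, Mg, Et2O, reflux; then 6, MgBr2·OEt2, CH2Cl2, −78 °C; aqueous quench
Reagents that add atoms: none
Why: Magnesium insertion gives 8, which adds to the aldehyde of 6 held in a five-membered MgBr2 chelate between the carbonyl oxygen and ring oxygen O1 (chelation-controlled Grignard addition to an α-alkoxy aldehyde); attack from the face of the C5 hydrogen, away from C4, sets C1′ as R (threo to C5). The hindered silyl acetal oxygen and the trans-disposed C3 silyl ether do not compete as chelating sites and both are inert to the reagent at −78 °C.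

Step 6
Reactants: 9 (1R)-1-[(2R,4S)-4,5-bis(tert-butyldimethylsilyloxy)oxolan-2-yl]dec-9-en-1-ol (both anomers)
Product: 10 tert-butyl{[(1R)-1-[(2R,4S)-4,5-bis(tert-butyldimethylsilyloxy)oxolan-2-yl]dec-9-enyl]oxy}diphenylsilane (both anomers)
Conditions: TBDPSCl, imidazole, DMAP (cat.), DMF, rt → 40 °C
Reagents that add atoms: tert-butyldiphenylsilyl chloride, CC(C)(C)[Si](Cl)(c1ccccc1)c1ccccc1
Why: Silylation of the only free hydroxyl with a bulkier, more acid-stable silyl chloride under nucleophilic catalysis; this ether will outlast the C3 tert-butyldimethylsilyl ether in step 8 and shields the ring face that must not be attacked in step 7.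

Step 7
Reactants: 10 tert-butyl{[(1R)-1-[(2R,4S)-4,5-bis(tert-butyldimethylsilyloxy)oxolan-2-yl]dec-9-enyl]oxy}diphenylsilane (both anomers); 11 1-bromopentane
Product: 15 tert-butyl{[(2S,3S,5R)-5-[(1R)-1-(tert-butyldiphenylsilyloxy)dec-9-enyl]-2-pentyloxolan-3-yl]oxy}dimethylsilane, via pentylmagnesium bromide 12 (not isolated), via dipentylzinc 13 (not isolated), via oxolan-2-ylium triflate 14 (not isolated)
Conditions: 11, Mg, Et2O; ZnCl2 (0.5 equiv), then 1,4-dioxane, filtration; 10, TMSOTf (1.2 equiv), CH2Cl2, −78 → −40 °C
Reagents that add atoms: none
Why: Grignard formation and transmetalation with ZnCl2 give 13; TMSOTf silylates the anomeric oxygen of 10 and expels it as a disiloxane to give 14, which 13 alkylates at C2 (Lewis acid-promoted substitution of a cyclic mixed acetal by a dialkylzinc). In the envelope of 14 that keeps the C3 silyloxy group pseudoequatorial, attack on the inside face brings pentyl in cis to the C3 oxygen and trans to the pseudoaxial C5 side chain, which sets C2 as S. A silyl ether at C3 cannot participate, whereas an ester would bridge to C2 and give the opposite outcome.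

Step 8
Reactants: 15 tert-butyl{[(2S,3S,5R)-5-[(1R)-1-(tert-butyldiphenylsilyloxy)dec-9-enyl]-2-pentyloxolan-3-yl]oxy}dimethylsilane
Product: 16 (2S,3S,5R)-5-[(1R)-1-(tert-butyldiphenylsilyloxy)dec-9-enyl]-2-pentyloxolan-3-ol
Conditions: CSA (0.2 equiv), MeOH/CH2Cl2 (1:1), 0 °C → rt
Reagents that add atoms: none
Why: Acid-catalysed methanolysis of silyl ethers discriminates strongly by the bulk and electronic character of the silyl group, so the tert-butyldimethylsilyl ether is cleaved while the tert-butyldiphenylsilyl ether, the alkene and the oxolane are left.

Step 9
Reactants: 16 (2S,3S,5R)-5-[(1R)-1-(tert-butyldiphenylsilyloxy)dec-9-enyl]-2-pentyloxolan-3-ol; 17 tetradecanoic acid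
Product: 18 (2S,3S,5R)-5-[(1R)-1-(tert-butyldiphenylsilyloxy)dec-9-enyl]-2-pentyloxolan-3-yl tetradecanoate
Conditions: DCC, DMAP, CH2Cl2, 0 °C → rt
Reagents that add atoms: none
Why: Steglich esterification: the carbodiimide activates 17 and DMAP transfers the acyl group to the hindered C3 hydroxyl; the C3–O bond is not broken, so the configuration is retained.

Step 10
Reactants: 18 (2S,3S,5R)-5-[(1R)-1-(tert-butyldiphenylsilyloxy)dec-9-enyl]-2-pentyloxolan-3-yl tetradecanoate
Product: 19 (2S,3S,5R)-5-[(1R)-1-hydroxydec-9-enyl]-2-pentyloxolan-3-yl tetradecanoate (CNP0275561.1)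
Conditions: HF·pyridine, pyridine, THF, 0 °C → rt
Reagents that add atoms: none
Why: Fluoride-driven Si–O cleavage under buffered, weakly acidic conditions leaves the ester and the terminal alkene untouched; acyl migration to C1′ is not expected because the two oxygens are trans-disposed across the ring.

## Compound list

1 | (1S,4R)-cis-4-acetoxycyclopent-2-en-1-ol | CC(=O)O[C@@H]1C[C@H](O)C=C1 | starting material
2 | (1R,4S)-4-(tert-butyldimethylsilyloxy)cyclopent-2-en-1-yl acetate | CC(=O)O[C@@H]1C[C@H](O[Si](C)(C)C(C)(C)C)C=C1 | intermediate
3 | (1R,4S)-4-(tert-butyldimethylsilyloxy)cyclopent-2-en-1-ol | O[C@@H]1C[C@H](O[Si](C)(C)C(C)(C)C)C=C1 | intermediate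
4 | (2S,4R)-2-(tert-butyldimethylsilyloxy)-4-hydroxypentanedial | O=C[C@H](O)C[C@H](O[Si](C)(C)C(C)(C)C)C=O | intermediate
5 | (2R,4S)-4-(tert-butyldimethylsilyloxy)-5-hydroxyoxolane-2-carbaldehyde, both anomers (target numbering: C2 lactol, 3S silyl ether, 5R formyl) | O=C[C@H]1C[C@H](O[Si](C)(C)C(C)(C)C)C(O)O1 | intermediate
6 | (2R,4S)-4,5-bis(tert-butyldimethylsilyloxy)oxolane-2-carbaldehyde, both anomers | O=C[C@H]1C[C@H](O[Si](C)(C)C(C)(C)C)C(O[Si](C)(C)C(C)(C)C)O1 | intermediate
7 | 9-bromonon-1-ene | C=CCCCCCCCBr | starting material
8 | non-8-enylmagnesium bromide | C=CCCCCCCC[Mg]Br | intermediate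
9 | (1R)-1-[(2R,4S)-4,5-bis(tert-butyldimethylsilyloxy)oxolan-2-yl]dec-9-en-1-ol, both anomers | C=CCCCCCCC[C@@H](O)[C@H]1C[C@H](O[Si](C)(C)C(C)(C)C)C(O[Si](C)(C)C(C)(C)C)O1 | intermediate
10 | tert-butyl{[(1R)-1-[(2R,4S)-4,5-bis(tert-butyldimethylsilyloxy)oxolan-2-yl]dec-9-enyl]oxy}diphenylsilane, both anomers | C=CCCCCCCC[C@@H](O[Si](c1ccccc1)(c1ccccc1)C(C)(C)C)[C@H]1C[C@H](O[Si](C)(C)C(C)(C)C)C(O[Si](C)(C)C(C)(C)C)O1 | intermediate
11 | 1-bromopentane | CCCCCBr | starting material
12 | pentylmagnesium bromide | CCCCC[Mg]Br | intermediate
13 | dipentylzinc | CCCCC[Zn]CCCCC | intermediate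
14 | (3S,5R)-3-(tert-butyldimethylsilyloxy)-5-[(1R)-1-(tert-butyldiphenylsilyloxy)dec-9-enyl]oxolan-2-ylium triflate | C=CCCCCCCC[C@@H](O[Si](c1ccccc1)(c1ccccc1)C(C)(C)C)[C@H]1C[C@H](O[Si](C)(C)C(C)(C)C)C=[O+]1.[O-]S(=O)(=O)C(F)(F)F | intermediate
15 | tert-butyl{[(2S,3S,5R)-5-[(1R)-1-(tert-butyldiphenylsilyloxy)dec-9-enyl]-2-pentyloxolan-3-yl]oxy}dimethylsilane | C=CCCCCCCC[C@@H](O[Si](c1ccccc1)(c1ccccc1)C(C)(C)C)[C@H]1C[C@H](O[Si](C)(C)C(C)(C)C)[C@H](CCCCC)O1 | intermediate
16 | (2S,3S,5R)-5-[(1R)-1-(tert-butyldiphenylsilyloxy)dec-9-enyl]-2-pentyloxolan-3-ol | C=CCCCCCCC[C@@H](O[Si](c1ccccc1)(c1ccccc1)C(C)(C)C)[C@H]1C[C@H](O)[C@H](CCCCC)O1 | intermediate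
17 | tetradecanoic acid | CCCCCCCCCCCCCC(=O)O | starting material
18 | (2S,3S,5R)-5-[(1R)-1-(tert-butyldiphenylsilyloxy)dec-9-enyl]-2-pentyloxolan-3-yl tetradecanoate | C=CCCCCCCC[C@@H](O[Si](c1ccccc1)(c1ccccc1)C(C)(C)C)[C@H]1C[C@H](OC(=O)CCCCCCCCCCCCC)[C@H](CCCCC)O1 | intermediate
19 | (2S,3S,5R)-5-[(1R)-1-hydroxydec-9-enyl]-2-pentyloxolan-3-yl tetradecanoate | C=CCCCCCCC[C@@H](O)[C@H]1C[C@H](OC(=O)CCCCCCCCCCCCC)[C@H](CCCCC)O1 | target

## Step count and least certain steps

Total step count: 10 (the organometallic reagents 8, 12 and 13 are made in the flask within steps 5 and 7). Longest linear sequence: 10 steps, from 1 to 19.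

**Step 3 (key step).** The likely failures are incomplete reduction of peroxidic intermediates, epimerisation of the C5 α-oxy aldehyde on handling, and 1,3-shift of the silyl group to the free oxygen in the open form 4, which would interchange the two termini and lower the enantiomeric purity. Hydrate and hemiacetal oligomer formation would also make purification of 5 impractical, which is why it is carried on crude.

The fallback sets out from 3 and returns at 5. Upjohn dihydroxylation (OsO4 catalytic, NMO, acetone/water) should add to the alkene face opposite the two allylic oxygens and give (1R,2S,3S,4S)-4-(tert-butyldimethylsilyloxy)cyclopentane-1,2,3-triol F1. One equivalent of NaIO4 on silica gel in CH2Cl2 at 0 °C would then cleave the cis-2,3-diol, which forms the cyclic periodate ester far more readily than the trans-1,2 pair. The hydroxy dialdehyde would close to 5, whose ring oxygen is no longer available for a second glycol cleavage. This replaces ozonide chemistry by a peroxide-free, two-stage cleavage.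

**Step 7.** The likely failures are sluggish ionisation of the hindered anomeric silyl ether, loss of a proton from 14 to give an enol ether, and eroded facial selectivity, because a σ-bonded zinc alkyl is a less discriminating partner than a π-nucleophile when it must approach next to the C3 silyloxy group.

The fallback sets out from 10 and returns at 15. A Mukaiyama-type addition of 1-methoxy-1-(trimethylsilyloxy)ethene to the cation generated from 10 with catalytic TMSOTf (CH2Cl2, −78 °C) should give methyl 2-[(2S,3S,5R)-3-(tert-butyldimethylsilyloxy)-5-[(1R)-1-(tert-butyldiphenylsilyloxy)dec-9-enyl]oxolan-2-yl]acetate F4. This is a π-nucleophile, the class for which cis attack beside a ring oxygen substituent is best established. Reduction with i-Bu2AlH would give 2-[(2S,3S,5R)-3-(tert-butyldimethylsilyloxy)-5-[(1R)-1-(tert-butyldiphenylsilyloxy)dec-9-enyl]oxolan-2-yl]ethan-1-ol F5. Tosylation (TsCl, pyridine) would give 2-[(2S,3S,5R)-3-(tert-butyldimethylsilyloxy)-5-[(1R)-1-(tert-butyldiphenylsilyloxy)dec-9-enyl]oxolan-2-yl]ethyl 4-methylbenzenesulfonate F6. Li2CuCl4-catalysed coupling of F6 with propylmagnesium bromide would complete the pentyl chain without any hydrogenation and give 15.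

**Step 5.** The likely failure is poor facial selectivity, if chelation through the acetal-type ring oxygen is too weak and open-chain (Felkin–Anh) addition competes, giving the 1′S epimer.

The fallback sets out from 9, taken as the mixture of C1′ epimers, and returns at 9. Oxidation with Dess–Martin periodinane would give 1-[(2R,4S)-4,5-bis(tert-butyldimethylsilyloxy)oxolan-2-yl]dec-9-en-1-one F3. Reduction with LiBH(s-Bu)3 in THF at −78 °C, a bulky non-chelating hydride, should follow the Felkin–Anh model with O1 anti to the incoming hydride. For the ketone this leads to the same 1′R (threo) carbinol that chelation gives for the aldehyde. The stereocentre is then set by C–H rather than C–C bond formation.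

**Step 4.** The likely failures are silylation at a hydroxyl of a hydrate or of an aldehyde–lactol adduct instead of the anomeric hydroxyl, and base-induced epimerisation at C5 while the free aldehyde is exposed.

The fallback sets out from 5 and returns at 9 by inverting the order of steps 4 and 5. Crude 5 would be deprotonated at −78 °C with one equivalent of i-PrMgCl, so that the lactol is carried as its magnesium alkoxide, which does not open at that temperature. MgBr2·OEt2 and 8 would then alkylate the free aldehyde to give (1R)-1-[(2R,4S)-4-(tert-butyldimethylsilyloxy)-5-hydroxyoxolan-2-yl]dec-9-en-1-ol F2. Selective silylation of the more reactive hemiacetal hydroxyl (TBSCl, one equivalent, imidazole, CH2Cl2, −20 °C) in preference to the hindered C1′ carbinol would give 9.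

## Further compounds

F1 | step 3 | (1R,2S,3S,4S)-4-(tert-butyldimethylsilyloxy)cyclopentane-1,2,3-triol | O[C@@H]1C[C@H](O[Si](C)(C)C(C)(C)C)[C@@H](O)[C@H]1O
F2 | step 4 | (1R)-1-[(2R,4S)-4-(tert-butyldimethylsilyloxy)-5-hydroxyoxolan-2-yl]dec-9-en-1-ol | C=CCCCCCCC[C@@H](O)[C@H]1C[C@H](O[Si](C)(C)C(C)(C)C)C(O)O1
F3 | step 5 | 1-[(2R,4S)-4,5-bis(tert-butyldimethylsilyloxy)oxolan-2-yl]dec-9-en-1-one | C=CCCCCCCCC(=O)[C@H]1C[C@H](O[Si](C)(C)C(C)(C)C)C(O[Si](C)(C)C(C)(C)C)O1
F4 | step 7 | methyl 2-[(2S,3S,5R)-3-(tert-butyldimethylsilyloxy)-5-[(1R)-1-(tert-butyldiphenylsilyloxy)dec-9-enyl]oxolan-2-yl]acetate | C=CCCCCCCC[C@@H](O[Si](c1ccccc1)(c1ccccc1)C(C)(C)C)[C@H]1C[C@H](O[Si](C)(C)C(C)(C)C)[C@H](CC(=O)OC)O1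
F5 | step 7 | 2-[(2S,3S,5R)-3-(tert-butyldimethylsilyloxy)-5-[(1R)-1-(tert-butyldiphenylsilyloxy)dec-9-enyl]oxolan-2-yl]ethan-1-ol | C=CCCCCCCC[C@@H](O[Si](c1ccccc1)(c1ccccc1)C(C)(C)C)[C@H]1C[C@H](O[Si](C)(C)C(C)(C)C)[C@H](CCO)O1
F6 | step 7 | 2-[(2S,3S,5R)-3-(tert-butyldimethylsilyloxy)-5-[(1R)-1-(tert-butyldiphenylsilyloxy)dec-9-enyl]oxolan-2-yl]ethyl 4-methylbenzenesulfonate | C=CCCCCCCC[C@@H](O[Si](c1ccccc1)(c1ccccc1)C(C)(C)C)[C@H]1C[C@H](O[Si](C)(C)C(C)(C)C)[C@H](CCOS(=O)(=O)c2ccc(C)cc2)O1
A1 | alternative 1 | (R)-2-(benzyloxy)undec-10-enal | C=CCCCCCCC[C@@H](OCc1ccccc1)C=O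
A2 | alternative 1 | (R)-dimethyl(oct-1-en-3-yl)phenylsilane | C=C[C@@H](CCCCC)[Si](C)(C)c1ccccc1
A3 | alternative 1 | [(2S,3R,5R)-5-[(1R)-1-(benzyloxy)dec-9-enyl]-2-pentyloxolan-3-yl]dimethyl(phenyl)silane | C=CCCCCCCC[C@@H](OCc1ccccc1)[C@H]1C[C@@H]([Si](C)(C)c2ccccc2)[C@H](CCCCC)O1
A4 | alternative 1 | (2S,3R,5R)-5-[(1R)-1-(benzyloxy)dec-9-enyl]-2-pentyloxolan-3-ol | C=CCCCCCCC[C@@H](OCc1ccccc1)[C@H]1C[C@@H](O)[C@H](CCCCC)O1
A5 | alternative 2 | (1R,3S)-1-[(4R)-2,2-dimethyl-1,3-dioxolan-4-yl]pent-4-ene-1,3-diol | C=C[C@@H](O)C[C@@H](O)[C@H]1COC(C)(C)O1
A6 | alternative 2 | (3aS,5R,6aS)-5-[(4R)-2,2-dimethyl-1,3-dioxolan-4-yl]hexahydrofuro[3,2-b]furan-2-one (cis-fused 2,6-dioxabicyclo[3.3.0]octan-3-one) | CC2(C)OC[C@@H](O2)[C@H]1C[C@@H]3OC(=O)C[C@@H]3O1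
A7 | alternative 3 | (4R)-1-diazo-4-[(4R)-2,2-dimethyl-1,3-dioxolan-4-yl]-4-(prop-2-en-1-yloxy)butan-2-one | C=CCO[C@H](CC(=O)C=[N+]=[N-])[C@H]1COC(C)(C)O1
A8 | alternative 3 | (2S,5R)-2-allyl-5-[(4R)-2,2-dimethyl-1,3-dioxolan-4-yl]oxolan-3-one | CC2(C)OC[C@@H](O2)[C@H]1CC(=O)[C@H](CC=C)O1
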